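The route rests on cutting two bonds of the (E)-C2'=C3' alkene that ties the arene ring to the chain: C1'–C2' and C3'–CH3. The C3' methyl and the benzylic carbon C1' sit cis, the imprint of syn methyl–metal addition to a terminal C2'≡C3' alkyne, so one pot (zirconium-catalysed methylalumination, then nickel-catalysed benzylation) delivers the methyl group, the alkene geometry and the aryl–chain bond, leaving the oxolane ring and all three stereocentres alone. The precursor is alkyne 27 (C2'–C15'): terminal alkyne, (5'S)-OTES, two (E)-trisubstituted alkenes and the cis-(12'S,14'S)-oxolane as its C14' TBS ether; its partner is benzylic chloride 32.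

Key step: step 19

Remarks on the chemistry:
- Locants C1'–C15' run from the benzylic carbon to the CMe2 carbon of the oxolane. The target is read as (5'S,12'S,14'S), with the C12' and C14' substituents cis on the ring.
- C14'–OH is carried as a TBS ether, so that its late removal with HF·pyridine spares the allylic acetate. C5'–OH is carried as a TES ether.
- 4-Methoxy-2-methylphenol, allenylboronic acid pinacol ester, (S)-TRIP, Cp2Zr(H)Cl and 2,2-dimethylfuran-3(2H)-one are taken as commercial.

Step 1
Reactants: 1 L-malic acid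
Product: 3 (3S)-3-hydroxy-4-methoxy-4-oxobutanoic acid (1-methyl hydrogen L-malate), via trifluoroacetoxysuccinic anhydride 2 (not isolated)
Conditions: (CF3CO)2O, 0 °C → rt; evaporate; MeOH, 0 °C → rt
Reagents that add atoms: methanol, CO
Why: Trifluoroacetic anhydride closes the five-membered anhydride and acylates the hydroxyl, and regioselective alcoholysis of this anhydride by methanol at the carbonyl activated by the neighbouring trifluoroacetoxy group (with methanolysis of the trifluoroacetate) should give the 1-monoester without touching the C–O stereocentre.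

Step 2
Reactants: 3 (3S)-3-hydroxy-4-methoxy-4-oxobutanoic acid
Product: 5 (4S)-4-hydroxy-5,5-dimethyloxolan-2-one, via dihydroxy acid 4 (not isolated)
Conditions: MeMgBr (5 eq), THF, 0 °C → rt; aq. HCl; TsOH (cat.), CH2Cl2, rt
Reagents that add atoms: methylmagnesium bromide, C[Mg]Br
Why: Grignard addition, in which two equivalents only deprotonate the hydroxyl and the acid, the magnesium carboxylate stays inert, and double methyl addition to the ester gives the tertiary carbinol that lactonises onto the C4 acid on acidification, the stereocentre (future C14') being a spectator.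

Step 3
Reactants: 5 (4S)-4-hydroxy-5,5-dimethyloxolan-2-one
Product: 6 (4S)-4-(tert-butyldimethylsilyloxy)-5,5-dimethyloxolan-2-one
Conditions: TBSOTf, 2,6-lutidine, CH2Cl2, −78 → 0 °C
Reagents that add atoms: tert-butyldimethylsilyl triflate, CC(C)(C)[Si](C)(C)OS(=O)(=O)C(F)(F)F
Why: Silylation with the reactive triflate and a hindered weak base should protect the neopentyl-type secondary alcohol quickly, before base-induced β-elimination of the lactone can compete.

Step 4
Reactants: 6 (4S)-4-(tert-butyldimethylsilyloxy)-5,5-dimethyloxolan-2-one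
Product: 8 (4S)-4-(tert-butyldimethylsilyloxy)-5,5-dimethyloxolan-2-yl acetate (anomer mixture), via aluminium hemiacetal 7 (not isolated)
Conditions: i-Bu2AlH, CH2Cl2, −78 °C; then pyridine, DMAP, Ac2O, −78 → −20 °C
Reagents that add atoms: acetic anhydride, CC(=O)OC(C)=O
Why: Reductive acetylation, in which one hydride adds to the lactone at −78 °C to give a stable tetrahedral aluminium hemiacetal that DMAP-catalysed acetylation traps in the same flask, so the ring never opens and both anomers serve because the next step passes through the oxocarbenium ion.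

Step 5
Reactants: 9 pent-3-yn-1-ol
Product: 10 5-iodopent-2-yne
Conditions: I2, PPh3, imidazole, CH2Cl2, 0 °C → rt
Reagents that add atoms: iodine, II
Why: Appel-type iodination converts the primary alcohol through its alkoxyphosphonium salt into the iodide by SN2 displacement, the internal alkyne being inert.

Step 6
Reactants: 10 5-iodopent-2-yne; 11 ethyl but-2-ynoate
Product: 15 ethyl (2E)-3-methyloct-2-en-6-ynoate, via pent-3-ynyllithium 12 (not isolated), via lithium dipentynylcuprate 13 (not isolated), via alkenylcuprate adduct 14 (not isolated)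
Conditions: 10, t-BuLi (2 eq), Et2O, −78 °C; CuI (0.5 eq), THF, −40 °C; 11, −78 °C; MeOH, −78 °C
Reagents that add atoms: none
Why: Iodine–lithium exchange and CuI give the dialkylcuprate, whose conjugate addition to the ynoate is a syn carbocupration, and protonation of the alkenylcuprate at −78 °C with retention should place the new chain trans to the ester, which is the (E)-C6'=C7' alkene.

Step 7
Reactants: 15 ethyl (2E)-3-methyloct-2-en-6-ynoate
Product: 16 (2E)-3-methyloct-2-en-6-yn-1-ol
Conditions: i-Bu2AlH (2.2 eq), CH2Cl2, −78 °C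
Reagents that add atoms: none
Why: Hydride 1,2-reduction of the conjugated ester at −78 °C should stop at the allylic alcohol and leave the alkene geometry and the alkyne untouched.

Step 8
Reactants: 16 (2E)-3-methyloct-2-en-6-yn-1-ol
Product: 17 tert-butyldimethyl{[(2E)-3-methyloct-2-en-6-yn-1-yl]oxy}silane
Conditions: TBSCl, imidazole, CH2Cl2, rt
Reagents that add atoms: tert-butyldimethylsilyl chloride, CC(C)(C)[Si](C)(C)Cl
Why: Imidazole-assisted silylation masks the primary allylic alcohol for the organometallic steps that follow.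

Step 9
Reactants: 17 tert-butyldimethyl{[(2E)-3-methyloct-2-en-6-yn-1-yl]oxy}silane
Product: 19 tert-butyl{[(2E,6E)-7-iodo-3-methylocta-2,6-dien-1-yl]oxy}dimethylsilane, via alkenylzirconocene chloride 18 (not isolated)
Conditions: Cp2Zr(H)Cl (2 eq), THF, rt → 50 °C; I2, 0 °C
Reagents that add atoms: iodine, II
Why: Hydrozirconation adds Zr–H syn across the internal alkyne, excess reagent with gentle warming should equilibrate the metal onto the less hindered methyl-bearing carbon (future C11'), and iodinolysis with retention then gives the (E)-alkenyl iodide while the trisubstituted alkene does not react.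

Step 10
Reactants: 19 tert-butyl{[(2E,6E)-7-iodo-3-methylocta-2,6-dien-1-yl]oxy}dimethylsilane; 8 (4S)-4-(tert-butyldimethylsilyloxy)-5,5-dimethyloxolan-2-yl acetate
Product: 22 (3S,5S)-3-(tert-butyldimethylsilyloxy)-5-[(2E,6E)-8-(tert-butyldimethylsilyloxy)-6-methylocta-2,6-dien-2-yl]-2,2-dimethyloxolane, via alkenyllithium 20 (not isolated), via alkenyl(dimethyl)alane 21 (not isolated)
Conditions: 19 (1.5 eq), t-BuLi (3 eq), Et2O, −78 °C; Me2AlCl (1.5 eq), −78 → 0 °C; 8, CH2Cl2, −78 → 0 °C
Reagents that add atoms: none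
Why: C-glycosylation-type substitution of a lactol acetate by an alkenylalane, in which exchange and Li-to-Al transmetalation keep the alkene geometry, the Lewis acidic alane ionises the anomeric acetate, and the alkenyl group (methyl being the poorest migrating group on aluminium) should add to the oxolanyl oxocarbenium ion by inside attack on the envelope whose C14'–OTBS group is pseudoaxial, setting C12' as S with the alkenyl group cis to the silyloxy group.

Step 11
Reactants: 22 (3S,5S)-3-(tert-butyldimethylsilyloxy)-5-[(2E,6E)-8-(tert-butyldimethylsilyloxy)-6-methylocta-2,6-dien-2-yl]-2,2-dimethyloxolane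
Product: 23 (2E,6E)-7-[(2S,4S)-4-(tert-butyldimethylsilyloxy)-5,5-dimethyloxolan-2-yl]-3-methylocta-2,6-dien-1-ol
Conditions: PPTS (0.2 eq), MeOH, rt
Reagents that add atoms: none
Why: Acid-catalysed methanolysis should remove the unhindered primary allylic TBS ether far faster than the secondary one flanked by the quaternary C15', so only C5'–OH is freed.

Step 12
Reactants: 23 (2E,6E)-7-[(2S,4S)-4-(tert-butyldimethylsilyloxy)-5,5-dimethyloxolan-2-yl]-3-methylocta-2,6-dien-1-ol
Product: 24 (2E,6E)-7-[(2S,4S)-4-(tert-butyldimethylsilyloxy)-5,5-dimethyloxolan-2-yl]-3-methylocta-2,6-dienal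
Conditions: MnO2, CH2Cl2, rt
Reagents that add atoms: none
Why: MnO2 oxidises allylic alcohols selectively to enals under neutral conditions, without over-oxidation and with the (E) geometry expected to hold.

Step 13
Reactants: 24 (2E,6E)-7-[(2S,4S)-4-(tert-butyldimethylsilyloxy)-5,5-dimethyloxolan-2-yl]-3-methylocta-2,6-dienal
Product: 26 (4S,5E,9E)-10-[(2S,4S)-4-(tert-butyldimethylsilyloxy)-5,5-dimethyloxolan-2-yl]-6-methylundeca-5,9-dien-1-yn-4-ol, via homopropargyl pinacol borate 25 (not isolated)
Conditions: allenyl-B(pin) (1.5 eq), (S)-TRIP (10 mol %), 4 Å MS, toluene, −20 °C; aq. NaHCO3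
Reagents that add atoms: allenylboronic acid pinacol ester, C=C=CB1OC(C)(C)C(C)(C)O1
Why: Brønsted acid-catalysed propargylation, in which the chiral phosphoric acid holds allenylboronate and aldehyde in a closed six-membered chair transition state (SE2' transfer, so only the homopropargylic alcohol forms) and the (S)-catalyst is chosen to expose the Si face of the enal, which should set C5' as S under reagent control with the distant oxolane stereocentres having no say.

Step 14
Reactants: 26 (4S,5E,9E)-10-[(2S,4S)-4-(tert-butyldimethylsilyloxy)-5,5-dimethyloxolan-2-yl]-6-methylundeca-5,9-dien-1-yn-4-ol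
Product: 27 triethyl{[(4S,5E,9E)-10-[(2S,4S)-4-(tert-butyldimethylsilyloxy)-5,5-dimethyloxolan-2-yl]-6-methylundeca-5,9-dien-1-yn-4-yl]oxy}silane
Conditions: TESCl, imidazole, CH2Cl2, 0 °C
Reagents that add atoms: chlorotriethylsilane, CC[Si](Cl)(CC)CC
Why: Silylation masks the secondary alcohol as an ether that is inert to organoaluminium reagents and later comes off under conditions that leave the TBS ether in place.

Step 15
Reactants: 28 4-methoxy-2-methylphenol
Product: 29 2-hydroxy-5-methoxy-3-methylbenzaldehyde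
Conditions: MgCl2, Et3N, (CH2O)n, MeCN, reflux
Reagents that add atoms: paraformaldehyde (as formaldehyde), C=O
Why: Magnesium-mediated ortho-formylation (Casnati–Skattebøl), in which the magnesium phenoxide delivers formaldehyde to the only free ortho position and a second formaldehyde oxidises the benzylic alkoxide by hydride transfer, so the aldehyde should form regiospecifically.

Step 16
Reactants: 29 2-hydroxy-5-methoxy-3-methylbenzaldehyde
Product: 30 2,5-dimethoxy-3-methylbenzaldehyde
Conditions: MeI, K2CO3, DMF, rt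
Reagents that add atoms: iodomethane, CI
Why: Williamson O-methylation of the phenoxide gives the dimethyl ether that masks the hydroquinone until the last step.

Step 17
Reactants: 30 2,5-dimethoxy-3-methylbenzaldehyde
Product: 31 (2,5-dimethoxy-3-methylphenyl)methanol
Conditions: NaBH4, MeOH, 0 °C
Reagents that add atoms: none
Why: Borohydride reduction converts the aryl aldehyde cleanly into the benzylic alcohol.

Step 18
Reactants: 31 (2,5-dimethoxy-3-methylphenyl)methanol
Product: 32 1-(chloromethyl)-2,5-dimethoxy-3-methylbenzene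
Conditions: SOCl2, CH2Cl2, 0 °C → rt
Reagents that add atoms: thionyl chloride, O=S(Cl)Cl
Why: Chlorodehydroxylation through the chlorosulfite is fast for this electron-rich benzylic alcohol and gives the electrophile for the coupling.

Step 19
Reactants: 27 triethyl{[(4S,5E,9E)-10-[(2S,4S)-4-(tert-butyldimethylsilyloxy)-5,5-dimethyloxolan-2-yl]-6-methylundeca-5,9-dien-1-yn-4-yl]oxy}silane; 33 trimethylaluminium; 32 1-(chloromethyl)-2,5-dimethoxy-3-methylbenzene
Product: 35 1-[(2E,5S,6E,10E)-11-[(2S,4S)-4-(tert-butyldimethylsilyloxy)-5,5-dimethyloxolan-2-yl]-3,7-dimethyl-5-(triethylsilyloxy)dodeca-2,6,10-trien-1-yl]-2,5-dimethoxy-3-methylbenzene, via alkenyl(dimethyl)alane 34 (not isolated)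
Conditions: 33 (2.5 eq), Cp2ZrCl2 (0.25 eq), ClCH2CH2Cl, 0 °C → rt; volatiles off; 32 (1.2 eq), NiCl2(PPh3)2 (5 mol %)/n-BuLi (10 mol %), THF, 0 °C → rt
Reagents that add atoms: none
Why: Cp2ZrCl2 and Me3Al form a methylzirconium–aluminium species that adds CH3 and metal syn across the terminal alkyne, CH3 to the internal carbon C3' and the metal (after Zr-to-Al exchange) to C2', giving the (E)-alkenyl(dimethyl)alane 34. Zerovalent nickel, generated from NiCl2(PPh3)2 and n-BuLi, inserts into the benzylic C–Cl bond of 32, the alkenyl group passes from aluminium to nickel, and reductive elimination forms C1'–C2' with retention of the alkene geometry. The closest known reaction type is the Negishi zirconium-catalysed carboalumination of terminal alkynes followed by nickel- or palladium-catalysed coupling of the alkenylalane with benzylic chlorides, as practised for prenylated quinones. No ring is closed and no stereocentre is created, and C5', C12' and C14' are untouched. The step needs regioselectivity (CH3 to C3') and syn stereospecificity to deliver the (E)-C2'=C3' alkene; the terminal alkyne secures the former, the concerted syn addition and the stereoretentive coupling the latter, and the C5' oxygen is kept as a silyl ether so that no chelating alkoxide can isomerise the alane. Because the benzylic carbon is the electrophile, no allylic transposition across C1'–C3' is possible, and the trisubstituted alkenes, silyl ethers, oxolane and aryl ethers are spectators.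

Step 20
Reactants: 35 1-[(2E,5S,6E,10E)-11-[(2S,4S)-4-(tert-butyldimethylsilyloxy)-5,5-dimethyloxolan-2-yl]-3,7-dimethyl-5-(triethylsilyloxy)dodeca-2,6,10-trien-1-yl]-2,5-dimethoxy-3-methylbenzene
Product: 36 (2E,5S,6E,10E)-11-[(2S,4S)-4-(tert-butyldimethylsilyloxy)-5,5-dimethyloxolan-2-yl]-1-(2,5-dimethoxy-3-methylphenyl)-3,7-dimethyldodeca-2,6,10-trien-5-ol
Conditions: PPTS (0.2 eq), MeOH/CH2Cl2, 0 °C
Reagents that add atoms: none
Why: Mild acid-catalysed methanolysis should cleave the triethylsilyl ether selectively, because the hindered TBS ether reacts far more slowly and the aryl methyl ethers and alkenes are inert.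

Step 21
Reactants: 36 (2E,5S,6E,10E)-11-[(2S,4S)-4-(tert-butyldimethylsilyloxy)-5,5-dimethyloxolan-2-yl]-1-(2,5-dimethoxy-3-methylphenyl)-3,7-dimethyldodeca-2,6,10-trien-5-ol
Product: 37 (2E,5S,6E,10E)-11-[(2S,4S)-4-(tert-butyldimethylsilyloxy)-5,5-dimethyloxolan-2-yl]-1-(2,5-dimethoxy-3-methylphenyl)-3,7-dimethyldodeca-2,6,10-trien-5-yl acetate
Conditions: Ac2O, pyridine, DMAP (cat.), CH2Cl2, 0 °C → rt
Reagents that add atoms: acetic anhydride, CC(=O)OC(C)=O
Why: DMAP-catalysed acylation esterifies the only free hydroxyl with retention at C5', since the C–O bond is not broken.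

Step 22
Reactants: 37 (2E,5S,6E,10E)-11-[(2S,4S)-4-(tert-butyldimethylsilyloxy)-5,5-dimethyloxolan-2-yl]-1-(2,5-dimethoxy-3-methylphenyl)-3,7-dimethyldodeca-2,6,10-trien-5-yl acetate
Product: 38 (2E,5S,6E,10E)-1-(2,5-dimethoxy-3-methylphenyl)-11-[(2S,4S)-4-hydroxy-5,5-dimethyloxolan-2-yl]-3,7-dimethyldodeca-2,6,10-trien-5-yl acetate
Conditions: HF·pyridine (excess), pyridine, THF, 0 °C → rt
Reagents that add atoms: none
Why: Fluoride-driven desilylation forms the strong Si–F bond and frees C14'–OH, while the allylic acetate, which is at risk with basic fluoride sources, should survive these mildly acidic buffered conditions.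

Step 23
Reactants: 38 (2E,5S,6E,10E)-1-(2,5-dimethoxy-3-methylphenyl)-11-[(2S,4S)-4-hydroxy-5,5-dimethyloxolan-2-yl]-3,7-dimethyldodeca-2,6,10-trien-5-yl acetate
Product: 40 (2E,5S,6E,10E)-1-(2,5-dihydroxy-3-methylphenyl)-11-[(2S,4S)-4-hydroxy-5,5-dimethyloxolan-2-yl]-3,7-dimethyldodeca-2,6,10-trien-5-yl acetate (target), via acetoxy quinone 39 (not isolated)
Conditions: (NH4)2Ce(NO3)6 (2.5 eq), MeCN/H2O (2:1), 0 °C, 15 min; then aq. Na2S2O4, EtOAc, rt, under argon
Reagents that add atoms: water, O
Why: Oxidative demethylation, in which (NH4)2Ce(NO3)6 oxidises the 1,4-dimethoxyarene by two single-electron transfers with water adding to the ring and methanol leaving to give the p-quinone, and dithionite then reduces the quinone to the hydroquinone without affecting the acetate, the alkenes or the stereocentres.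

Compound list
1 | L-malic acid, (2S)-2-hydroxybutanedioic acid | O[C@@H](CC(=O)O)C(=O)O | starting material
2 | (3S)-3-(trifluoroacetoxy)oxolane-2,5-dione (trifluoroacetoxysuccinic anhydride), not isolated | O=C1C[C@H](OC(=O)C(F)(F)F)C(=O)O1 | intermediate
3 | (3S)-3-hydroxy-4-methoxy-4-oxobutanoic acid (1-methyl hydrogen L-malate) | COC(=O)[C@@H](O)CC(=O)O | intermediate
4 | (3S)-3,4-dihydroxy-4-methylpentanoic acid (freed from its magnesium salt on acidification), not isolated | CC(C)(O)[C@@H](O)CC(=O)O | intermediate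
5 | (4S)-4-hydroxy-5,5-dimethyloxolan-2-one | O=C1C[C@H](O)C(C)(C)O1 | intermediate
6 | (4S)-4-(tert-butyldimethylsilyloxy)-5,5-dimethyloxolan-2-one | O=C1C[C@H](O[Si](C)(C)C(C)(C)C)C(C)(C)O1 | intermediate
7 | diisobutylaluminium hemiacetal of 6 (both anomers), not isolated | CC(C)C[Al](CC(C)C)OC1C[C@H](O[Si](C)(C)C(C)(C)C)C(C)(C)O1 | intermediate
8 | (4S)-4-(tert-butyldimethylsilyloxy)-5,5-dimethyloxolan-2-yl acetate (anomer mixture) | CC(=O)OC1C[C@H](O[Si](C)(C)C(C)(C)C)C(C)(C)O1 | intermediate
9 | pent-3-yn-1-ol | CC#CCCO | starting material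
10 | 5-iodopent-2-yne | CC#CCCI | intermediate
11 | ethyl but-2-ynoate | CC#CC(=O)OCC | starting material
12 | pent-3-ynyllithium, not isolated | [Li]CCC#CC | intermediate
13 | lithium bis(pent-3-ynyl)cuprate, not isolated | [Li+].CC#CCC[Cu-]CCC#CC | intermediate
14 | lithium alkenyl(pent-3-ynyl)cuprate, the syn adduct with copper on C2 cis to the new chain, not isolated | [Li+].CCOC(=O)/C([Cu-]CCC#CC)=C(\C)CCC#CC | intermediate
15 | ethyl (2E)-3-methyloct-2-en-6-ynoate | CCOC(=O)/C=C(\C)CCC#CC | intermediate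
16 | (2E)-3-methyloct-2-en-6-yn-1-ol | OC/C=C(\C)CCC#CC | intermediate
17 | tert-butyldimethyl{[(2E)-3-methyloct-2-en-6-yn-1-yl]oxy}silane | CC#CCC/C(C)=C/CO[Si](C)(C)C(C)(C)C | intermediate
18 | chlorobis(cyclopentadienyl)[(2E,6E)-8-(tert-butyldimethylsilyloxy)-6-methylocta-2,6-dien-2-yl]zirconium (cyclopentadienyl rings drawn σ-bound), not isolated | C/C(=C\CC/C(C)=C/CO[Si](C)(C)C(C)(C)C)[Zr](Cl)(C1C=CC=C1)C1C=CC=C1 | intermediate
19 | tert-butyl{[(2E,6E)-7-iodo-3-methylocta-2,6-dien-1-yl]oxy}dimethylsilane | C/C(I)=C\CC/C(C)=C/CO[Si](C)(C)C(C)(C)C | intermediate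
20 | alkenyllithium from 19 (lithium in place of iodine, geometry retained), not isolated | [Li]/C(C)=C/CC/C(C)=C/CO[Si](C)(C)C(C)(C)C | intermediate
21 | dimethyl[(2E,6E)-8-(tert-butyldimethylsilyloxy)-6-methylocta-2,6-dien-2-yl]alane, not isolated | C[Al](C)/C(C)=C/CC/C(C)=C/CO[Si](C)(C)C(C)(C)C | intermediate
22 | (3S,5S)-3-(tert-butyldimethylsilyloxy)-5-[(2E,6E)-8-(tert-butyldimethylsilyloxy)-6-methylocta-2,6-dien-2-yl]-2,2-dimethyloxolane (ring substituents cis) | CC(C)(C)[Si](C)(C)OC/C=C(\C)CC/C=C(\C)[C@@H]1C[C@H](O[Si](C)(C)C(C)(C)C)C(C)(C)O1 | intermediate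
23 | (2E,6E)-7-[(2S,4S)-4-(tert-butyldimethylsilyloxy)-5,5-dimethyloxolan-2-yl]-3-methylocta-2,6-dien-1-ol | OC/C=C(\C)CC/C=C(\C)[C@@H]1C[C@H](O[Si](C)(C)C(C)(C)C)C(C)(C)O1 | intermediate
24 | (2E,6E)-7-[(2S,4S)-4-(tert-butyldimethylsilyloxy)-5,5-dimethyloxolan-2-yl]-3-methylocta-2,6-dienal | O=C/C=C(\C)CC/C=C(\C)[C@@H]1C[C@H](O[Si](C)(C)C(C)(C)C)C(C)(C)O1 | intermediate
25 | pinacol borate ester of 26 (O–B(pin) at C5'), not isolated | C#CC[C@H](OB1OC(C)(C)C(C)(C)O1)/C=C(\C)CC/C=C(\C)[C@@H]2C[C@H](O[Si](C)(C)C(C)(C)C)C(C)(C)O2 | intermediate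
26 | (4S,5E,9E)-10-[(2S,4S)-4-(tert-butyldimethylsilyloxy)-5,5-dimethyloxolan-2-yl]-6-methylundeca-5,9-dien-1-yn-4-ol | C#CC[C@H](O)/C=C(\C)CC/C=C(\C)[C@@H]1C[C@H](O[Si](C)(C)C(C)(C)C)C(C)(C)O1 | intermediate
27 | triethyl{[(4S,5E,9E)-10-[(2S,4S)-4-(tert-butyldimethylsilyloxy)-5,5-dimethyloxolan-2-yl]-6-methylundeca-5,9-dien-1-yn-4-yl]oxy}silane (C2'–C15' alkyne, C5' OTES, C14' OTBS) | C#CC[C@H](O[Si](CC)(CC)CC)/C=C(\C)CC/C=C(\C)[C@@H]1C[C@H](O[Si](C)(C)C(C)(C)C)C(C)(C)O1 | intermediate
28 | 4-methoxy-2-methylphenol | COc1ccc(O)c(C)c1 | starting material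
29 | 2-hydroxy-5-methoxy-3-methylbenzaldehyde | COc1cc(C)c(O)c(C=O)c1 | intermediate
30 | 2,5-dimethoxy-3-methylbenzaldehyde | COc1cc(C)c(OC)c(C=O)c1 | intermediate
31 | (2,5-dimethoxy-3-methylphenyl)methanol | COc1cc(C)c(OC)c(CO)c1 | intermediate
32 | 1-(chloromethyl)-2,5-dimethoxy-3-methylbenzene (2,5-dimethoxy-3-methylbenzyl chloride) | COc1cc(C)c(OC)c(CCl)c1 | intermediate
33 | trimethylaluminium | C[Al](C)C | starting material
34 | dimethyl[(1E,4S,5E,9E)-10-[(2S,4S)-4-(tert-butyldimethylsilyloxy)-5,5-dimethyloxolan-2-yl]-2,6-dimethyl-4-(triethylsilyloxy)undeca-1,5,9-trien-1-yl]alane, not isolated | C[Al](C)/C=C(\C)C[C@H](O[Si](CC)(CC)CC)/C=C(\C)CC/C=C(\C)[C@@H]1C[C@H](O[Si](C)(C)C(C)(C)C)C(C)(C)O1 | intermediate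
35 | 1-[(2E,5S,6E,10E)-11-[(2S,4S)-4-(tert-butyldimethylsilyloxy)-5,5-dimethyloxolan-2-yl]-3,7-dimethyl-5-(triethylsilyloxy)dodeca-2,6,10-trien-1-yl]-2,5-dimethoxy-3-methylbenzene | COc1cc(C)c(OC)c(C/C=C(\C)C[C@H](O[Si](CC)(CC)CC)/C=C(\C)CC/C=C(\C)[C@@H]2C[C@H](O[Si](C)(C)C(C)(C)C)C(C)(C)O2)c1 | intermediate
36 | (2E,5S,6E,10E)-11-[(2S,4S)-4-(tert-butyldimethylsilyloxy)-5,5-dimethyloxolan-2-yl]-1-(2,5-dimethoxy-3-methylphenyl)-3,7-dimethyldodeca-2,6,10-trien-5-ol | COc1cc(C)c(OC)c(C/C=C(\C)C[C@H](O)/C=C(\C)CC/C=C(\C)[C@@H]2C[C@H](O[Si](C)(C)C(C)(C)C)C(C)(C)O2)c1 | intermediate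
37 | (2E,5S,6E,10E)-11-[(2S,4S)-4-(tert-butyldimethylsilyloxy)-5,5-dimethyloxolan-2-yl]-1-(2,5-dimethoxy-3-methylphenyl)-3,7-dimethyldodeca-2,6,10-trien-5-yl acetate | COc1cc(C)c(OC)c(C/C=C(\C)C[C@H](OC(C)=O)/C=C(\C)CC/C=C(\C)[C@@H]2C[C@H](O[Si](C)(C)C(C)(C)C)C(C)(C)O2)c1 | intermediate
38 | (2E,5S,6E,10E)-1-(2,5-dimethoxy-3-methylphenyl)-11-[(2S,4S)-4-hydroxy-5,5-dimethyloxolan-2-yl]-3,7-dimethyldodeca-2,6,10-trien-5-yl acetate | COc1cc(C)c(OC)c(C/C=C(\C)C[C@H](OC(C)=O)/C=C(\C)CC/C=C(\C)[C@@H]2C[C@H](O)C(C)(C)O2)c1 | intermediate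
39 | (2E,5S,6E,10E)-11-[(2S,4S)-4-hydroxy-5,5-dimethyloxolan-2-yl]-3,7-dimethyl-1-(5-methyl-3,6-dioxocyclohexa-1,4-dien-1-yl)dodeca-2,6,10-trien-5-yl acetate, not isolated | CC(=O)O[C@H](/C=C(\C)CC/C=C(\C)[C@@H]1C[C@H](O)C(C)(C)O1)C/C(C)=C/CC1=CC(=O)C=C(C)C1=O | intermediate
40 | (2E,5S,6E,10E)-1-(2,5-dihydroxy-3-methylphenyl)-11-[(2S,4S)-4-hydroxy-5,5-dimethyloxolan-2-yl]-3,7-dimethyldodeca-2,6,10-trien-5-yl acetate | CC(=O)O[C@H](/C=C(\C)CC/C=C(\C)[C@@H]1C[C@H](O)C(C)(C)O1)C/C(C)=C/Cc1cc(O)cc(C)c1O | target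

Total step count: 23 (steps 1–4 oxolane piece, 5–9 alkenyl iodide, 10–14 assembly of the alkyne, 15–18 benzylic chloride, 19 key step, 20–23 endgame).
Longest linear sequence: 15 steps (steps 5–14 and 19–23, from pent-3-yn-1-ol).

Steps most likely to fail

1. Step 19. The alkenylalane may transfer too slowly to nickel because the ether oxygens of the substrate tie up aluminium, so protodemetalation on work-up, homocoupling of the benzylic chloride or its methylation by residual Me3Al would take over. Fallback, with the polarity of the coupling reversed and both partners isolable: setting out from 27, the methylalumination is run as before and alane 34 is quenched with I2 at −30 °C to give (1E,4S,5E,9E)-1-iodo-2,6-dimethyl-10-[(2S,4S)-4-(tert-butyldimethylsilyloxy)-5,5-dimethyloxolan-2-yl]-4-(triethylsilyloxy)undeca-1,5,9-triene F1. Chloride 32 is converted with Zn dust and LiCl in THF into (2,5-dimethoxy-3-methylbenzyl)zinc chloride F2. Negishi coupling of F1 with F2 under Pd(PPh3)4 (zerovalent palladium) in THF forms the same C1'–C2' bond with retention and comes back to the route at 35.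

2. Step 10. Facial discrimination in the attack on the oxolanyl oxocarbenium ion may be poor, giving a cis/trans mixture at C12', or methyl may be transferred from aluminium in place of the alkenyl group. Fallback, in which C12' is set by a catalyst and C14' by the ring: setting out from 19, exchange with t-BuLi (via 20) and quenching with 2-isopropoxy-4,4,5,5-tetramethyl-1,3,2-dioxaborolane gives the alkenyl pinacol boronate F3. Rhodium-catalysed asymmetric 1,4-addition of F3 to commercial 2,2-dimethylfuran-3(2H)-one ([Rh(OH)(BINAP)]2 with the BINAP enantiomer that delivers the 12'S adduct, dioxane/H2O, 35 °C) gives (5S)-5-[(2E,6E)-8-(tert-butyldimethylsilyloxy)-6-methylocta-2,6-dien-2-yl]-2,2-dimethyloxolan-3-one F4. Reduction with LiBH(s-Bu)3 at −78 °C, hydride entering anti to the alkenyl group, should give the cis alcohol (3S,5S)-5-[(2E,6E)-8-(tert-butyldimethylsilyloxy)-6-methylocta-2,6-dien-2-yl]-2,2-dimethyloxolan-3-ol F5. Silylation with TBSOTf and 2,6-lutidine comes back to the route at 22.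

3. Step 13. The catalyst may discriminate the enal faces insufficiently on this β,β-disubstituted enal, or uncatalysed background addition may intervene, so that both C5' epimers form. Fallback, resolution in place of asymmetric induction: setting out from 24, Barbier propargylation (propargyl bromide, Zn, THF/aq. NH4Cl) gives 26 together with its epimer (4R,5E,9E)-10-[(2S,4S)-4-(tert-butyldimethylsilyloxy)-5,5-dimethyloxolan-2-yl]-6-methylundeca-5,9-dien-1-yn-4-ol F6. Acylation with Amano lipase PS and vinyl acetate, which by the usual enantiopreference of lipases for secondary alcohols should take the 5'R epimer, converts F6 into (4R,5E,9E)-10-[(2S,4S)-4-(tert-butyldimethylsilyloxy)-5,5-dimethyloxolan-2-yl]-6-methylundeca-5,9-dien-1-yn-4-yl acetate F7. The unreacted alcohol is separated by chromatography, and the sequence comes back to the route at 26.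

Further compounds
F1 | step 19 | (1E,4S,5E,9E)-1-iodo-2,6-dimethyl-10-[(2S,4S)-4-(tert-butyldimethylsilyloxy)-5,5-dimethyloxolan-2-yl]-4-(triethylsilyloxy)undeca-1,5,9-triene | I/C=C(\C)C[C@H](O[Si](CC)(CC)CC)/C=C(\C)CC/C=C(\C)[C@@H]1C[C@H](O[Si](C)(C)C(C)(C)C)C(C)(C)O1
F2 | step 19 | (2,5-dimethoxy-3-methylbenzyl)zinc chloride | COc1cc(C)c(OC)c(C[Zn]Cl)c1
F3 | step 10 | tert-butyldimethyl{[(2E,6Z)-3-methyl-7-(4,4,5,5-tetramethyl-1,3,2-dioxaborolan-2-yl)octa-2,6-dien-1-yl]oxy}silane (boron in place of iodine, geometry retained) | C/C(=C\CC/C(C)=C/CO[Si](C)(C)C(C)(C)C)B1OC(C)(C)C(C)(C)O1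
F4 | step 10 | (5S)-5-[(2E,6E)-8-(tert-butyldimethylsilyloxy)-6-methylocta-2,6-dien-2-yl]-2,2-dimethyloxolan-3-one | CC(C)(C)[Si](C)(C)OC/C=C(\C)CC/C=C(\C)[C@@H]1CC(=O)C(C)(C)O1
F5 | step 10 | (3S,5S)-5-[(2E,6E)-8-(tert-butyldimethylsilyloxy)-6-methylocta-2,6-dien-2-yl]-2,2-dimethyloxolan-3-ol | CC(C)(C)[Si](C)(C)OC/C=C(\C)CC/C=C(\C)[C@@H]1C[C@H](O)C(C)(C)O1
F6 | step 13 | (4R,5E,9E)-10-[(2S,4S)-4-(tert-butyldimethylsilyloxy)-5,5-dimethyloxolan-2-yl]-6-methylundeca-5,9-dien-1-yn-4-ol | C#CC[C@@H](O)/C=C(\C)CC/C=C(\C)[C@@H]1C[C@H](O[Si](C)(C)C(C)(C)C)C(C)(C)O1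
F7 | step 13 | (4R,5E,9E)-10-[(2S,4S)-4-(tert-butyldimethylsilyloxy)-5,5-dimethyloxolan-2-yl]-6-methylundeca-5,9-dien-1-yn-4-yl acetate | C#CC[C@@H](OC(C)=O)/C=C(\C)CC/C=C(\C)[C@@H]1C[C@H](O[Si](C)(C)C(C)(C)C)C(C)(C)O1
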